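A one-step reaction has no competition. Here the suspects are a chain and a leak: free catalyst turns starting material into intermediate, reagent with second catalyst turns intermediate into target, and starting material meets target to give side product.

| flask | starting material | reagent | free catalyst | second catalyst | remark | time |
|---|---|---|---|---|---|---|
| amber | 0.32 M | 1.3 equiv | 2.4 mol% | 2.5 mol% | run made earlier |  |
| grey | 0.32 M | 1.3 equiv | 2.4 mol% | 1.7 mol% | run made earlier |  |
| ochre | 0.32 M | 1.3 equiv | 2.4 mol% | 3.8 mol% | run made earlier |  |
| green | 0.32 M | 1.3 equiv | 3.6 mol% | 2.5 mol% | run made earlier |  |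
| dusk | 0.32 M | 1.30 equiv (in portions, 2, over 4.0 d) | 2.4 mol% | 2.5 mol% | first portion at the start, last at 4.0 d | 5.0 d |
| dawn | 0.32 M (fed, over 4.0 d) | 1.30 equiv | 2.4 mol% | 2.5 mol% | all else is in the flask from the start; the feed brings no volume worth counting | 5.0 d |
| winter | 0.32 M | 1.30 equiv | 2.4 mol% | 2.5 mol% | everything together at the start | 5.0 d |
| midnight | 0.32 M | 1.30 equiv (fed, over 4.0 d) | 2.4 mol% | 2.5 mol% | all else is in the flask from the start; the feed brings no volume worth counting | 5.0 d |

| run | time / d | target / % | side product / % |
|---|---|---|---|
| amber | 0.500 | 31.6 | 11.1 |
| amber | 1.04 | 50.0 | 25.6 |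
| amber | 1.67 | 56.0 | 35.3 |
| amber | 2.08 | 58.5 | 37.7 |
| amber | 2.50 | 58.7 | 38.4 |
| amber | 3.00 | 59.0 | 40.1 |
| grey | 0.333 | 21.4 | 4.3 |
| grey | 0.500 | 30.8 | 9.8 |
| grey | 0.833 | 43.8 | 19.6 |
| grey | 1.67 | 56.3 | 33.9 |
| grey | 2.50 | 59.1 | 38.8 |
| grey | 4.00 | 61.1 | 39.1 |
| ochre | 0.333 | 24.5 | 5.8 |
| ochre | 0.500 | 34.2 | 12.2 |
| ochre | 0.833 | 45.5 | 23.4 |
| ochre | 1.67 | 55.1 | 36.3 |
| ochre | 2.50 | 58.4 | 39.8 |
| ochre | 4.00 | 59.4 | 40.1 |
| green | 0.833 | 57.4 | 21.6 |
| green | 1.67 | 68.1 | 29.3 |
| green | 2.50 | 70.0 | 29.4 |
| green | 3.00 | 68.9 | 30.6 |
| green | 4.00 | 69.0 | 29.4 |

(standard deviation of a reading: 0.5 percentage points)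

1. the flask that comes out highest in share of target in target plus side product, or "all alike" when all lie within 1.5 percentage points (dusk / dawn / winter / midnight / all alike)
2. share of target in target plus side product at the end, dusk
3. share of target in target plus side product at the end, dawn
4. share of target in target plus side product at the end, winter
5. share of target in target plus side product at the end, midnight

- percent here means starting material units held: one side product counts as two
- the numbers in the tables scatter by 0.5 percentage points (one standard deviation)
- on the list of suspects stand: starting material + free catalyst -> free catalyst + intermediate; reagent + second catalyst + intermediate -> second catalyst + target; starting material + target -> side product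

Amber, grey and ochre differ in second catalyst, yet they end alike, at 59.0%, 61.1% and 59.4% target. So we watch the split of starting material. Let m be the mean target that starting material meets as it goes, and L the target level, as a fraction of the charge, at which starting material goes equally fast into side product and intermediate. Each side step takes one starting material and one target, and side product counts double. So side product ends at 2m/(L+m).

Where target rises in step with the starting material consumed, m is half the final target. Amber's last reading then gives the balance level, a selectivity factor, of 1.18. Green gives 2.00, higher than amber, so we scale it with free catalyst.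

Winter has amber's charges, so our reckoning for it, 59.6% target, repeats amber's reading and tests nothing. We give dawn the same figure, taking its target to rise in step with starting material consumed as well. For midnight we have no m, but the forecast's share needs 0.145.

The forecast says dusk 70%, dawn 58.5%, winter 60%, midnight 78%, best midnight: “Withholding reagent parks material as intermediate until starting material is gone”.

The flasks give dusk 65.7%, dawn 58.6%, winter 60.1%, midnight 79.0%, best midnight.

    starting material + free catalyst → free catalyst + intermediate (k = 0.00180 M⁻¹ s⁻¹)
    reagent + second catalyst + intermediate → second catalyst + target (k = 0.0580 M⁻² s⁻¹)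
    starting material + target → side product (k = 3.70 × 10⁻⁵ M⁻¹ s⁻¹)

 Read backwards, midnight's m is 0.138, about half winter's 0.294. Now take dawn with 9.6 mol% free catalyst. Scaled, L becomes 4.71, and the same reckoning gives 16.3% side product. That flask ends with 16.2% side product and a target share of 83.8%.

The readings are calculated with made-up constants, and the scatter is random.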